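The indole core is cut at N1–C7a and C3–C3a, the two bonds that join the pyrrole atoms N1 and C3 to the neighbouring benzene carbons C7a and C3a. Since C5 and C6 both carry bromine, the aryne that corresponds to this cut is symmetric. One operation adds the nitrogen of a sulfonamido ketone to 4,5-dibromobenzyne, closes the pyrrole ring by attack of the resulting aryl anion on the carbonyl group and aromatises by loss of water. The precursors are an ortho-silyl aryl triflate carrying both bromines and N-tosylaminoacetone, whose ketone carbon becomes C3 with the future CH2N carbon attached. Bromination, amination, exchange of tosyl for methyl and N-oxidation finish the target.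

Key step: step 4

Remark: the target has no stereocentre; the only one that appears on the way, the carbinol carbon of hydroxyindoline 11, forms as a racemate and is removed in the same step.

Step 1
Reactants: 1 3,4-dibromophenol
Product: 2 4,5-dibromo-2-iodophenol
Conditions: NIS (1.0 equiv), TsOH·H2O (cat.), MeCN, 0 → 25 °C
Reagents that add atoms: N-iodosuccinimide, O=C1CCC(=O)N1I
Why: Electrophilic aromatic iodination of a phenol whose para position is blocked by bromine goes ortho to oxygen, and of the two ortho carbons the one not flanked by bromine should be attacked.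

Step 2
Reactants: 2 4,5-dibromo-2-iodophenol
Product: 6 4,5-dibromo-2-(trimethylsilyl)phenyl trifluoromethanesulfonate, via aryl silyl ether 3 (not isolated), via aryllithium 4 (not isolated), via lithium phenoxide 5 (not isolated)
Conditions: HMDS, THF, reflux, then evaporate; n-BuLi (1.05 equiv), THF, −100 °C; Tf2O, −100 → 25 °C
Reagents that add atoms: hexamethyldisilazane, C[Si](C)(C)N[Si](C)(C)C; trifluoromethanesulfonic anhydride, FC(F)(F)S(=O)(=O)OS(=O)(=O)C(F)(F)F
Why: O-silylation, iodine–lithium exchange (far faster than bromine–lithium exchange at −100 °C and giving an aryllithium with no halogen ortho to it), anionic 1,3 O-to-C silyl shift (retro-Brook rearrangement) and O-triflation of the phenoxide form the established one-flask sequence to ortho-silylaryl triflates.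

Step 3
Reactants: 7 aminoacetone hydrochloride; 8 4-toluenesulfonyl chloride
Product: 9 4-methyl-N-(2-oxopropyl)benzenesulfonamide (N-tosylaminoacetone)
Conditions: NaHCO3, CH2Cl2/H2O, 0 → 25 °C
Reagents that add atoms: none
Why: Schotten–Baumann N-sulfonylation in a two-phase medium, in which the amine is set free from its salt only gradually and should be captured by the sulfonyl chloride before it can self-condense to a dihydropyrazine.

Step 4
Reactants: 6 4,5-dibromo-2-(trimethylsilyl)phenyl trifluoromethanesulfonate (1.3 equiv); 9 N-tosylaminoacetone
Product: 12 5,6-dibromo-3-methyl-1-tosylindole, via 4,5-dibromobenzyne 10 (not isolated), via 3-hydroxyindoline 11 (not isolated)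
Conditions: CsF (3 equiv), MeCN, 25 °C; filter, evaporate; TsOH·H2O (cat.), toluene, 80 °C
Reagents that add atoms: none
Why: Fluoride attacks silicon of 6 and triflate leaves in a 1,2-elimination to give aryne 10; the sulfonamide anion of 9 (its N–H is far more acidic than the ketone α-hydrogens, so nitrogen and not the enolate is the nucleophile) adds to it and forms N1–C7a. The aryl anion so produced adds to the carbonyl carbon in a 5-exo-trig closure that forms C3–C3a and the pyrrole ring as the tertiary alkoxide of 11, which after protonation loses water by acid-catalysed E1 dehydration, driven by aromatisation, to give 12. The closest known reaction is the fluoride-induced annulation of ortho-silylaryl triflates with N-sulfonyl α-amino ketones to 3-hydroxyindolines and indoles. The carbinol centre of 11 forms as a racemate and disappears on dehydration, so no stereocontrol is needed. Regioselectivity does not arise because 10 is symmetric, and ring closure must outrun protonation of the aryl anion, which the aprotic medium and the intramolecular five-membered transition state should secure. The two electron-withdrawing bromines make the aryne more electrophilic and, with no metal present, should stay untouched.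

Step 5
Reactants: 12 5,6-dibromo-3-methyl-1-tosylindole
Product: 13 2,5,6-tribromo-3-methyl-1-tosylindole
Conditions: NBS (1.1 equiv), DMF, 25 °C, dark
Reagents that add atoms: N-bromosuccinimide, O=C1CCC(=O)N1Br
Why: Electrophilic aromatic bromination under ionic conditions should go to C2, the only free position of the pyrrole ring, since C4 and C7 on the benzene ring are deactivated by the adjacent bromines.

Step 6
Reactants: 13 2,5,6-tribromo-3-methyl-1-tosylindole
Product: 14 2,5,6-tribromo-3-(bromomethyl)-1-tosylindole
Conditions: NBS (1.05 equiv), AIBN (cat.), PhCF3, 85 °C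
Reagents that add atoms: N-bromosuccinimide, O=C1CCC(=O)N1Br
Why: Wohl–Ziegler radical bromination, in which, with the sulfonyl group on N1 and C2 blocked, hydrogen abstraction should occur at the C3 methyl group (its radical is conjugated with the indole π system) in preference to the tosyl methyl group, which the para sulfonyl group deactivates towards the electrophilic bromine atom.

Step 7
Reactants: 14 2,5,6-tribromo-3-(bromomethyl)-1-tosylindole; 15 dimethylamine
Product: 16 1-(2,5,6-tribromo-1-tosylindol-3-yl)-N,N-dimethylmethanamine (2,5,6-tribromo-1-tosylgramine)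
Conditions: Me2NH (2 M in THF, 3 equiv), THF, 0 → 25 °C
Reagents that add atoms: none
Why: SN2 displacement of the activated indol-3-ylmethyl bromide by a secondary amine, in which excess dimethylamine takes up HBr and suppresses quaternisation while the N-tosyl group keeps the bromide from ionising to an azafulvene.

Step 8
Reactants: 16 2,5,6-tribromo-1-tosylgramine
Product: 17 1-(2,5,6-tribromo-1H-indol-3-yl)-N,N-dimethylmethanamine (2,5,6-tribromogramine)
Conditions: KOH, 1,4-dioxane/H2O, 60 °C
Reagents that add atoms: none
Why: Alkaline hydrolysis of an N-sulfonylindole by attack of hydroxide at sulfur, made easy by the good tribromoindolide leaving group, with alcohol left out so that no alkyl sulfonate able to alkylate the amine can form.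

Step 9
Reactants: 17 2,5,6-tribromogramine
Product: 18 1-(2,5,6-tribromo-1-methylindol-3-yl)-N,N-dimethylmethanamine (2,5,6-tribromo-1-methylgramine)
Conditions: NaH (1.05 equiv), DMF, 0 °C; MeI (1.0 equiv), −20 → 0 °C
Reagents that add atoms: iodomethane, CI
Why: N-alkylation of the preformed sodium indolide, an anionic nucleophile that should consume one equivalent of iodomethane at low temperature much faster than the neutral tertiary amine undergoes Menshutkin quaternisation.

Step 10
Reactants: 18 2,5,6-tribromo-1-methylgramine
Product: 19 2,5,6-tribromo-1-methylgramine N-oxide (target)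
Conditions: mCPBA (1.05 equiv), CH2Cl2, 0 °C; filtration through basic Al2O3
Reagents that add atoms: 3-chloroperbenzoic acid, OOC(=O)c1cccc(Cl)c1
Why: Peracid oxidation of a tertiary amine to its N-oxide, which should be much faster than attack on the electron-poor, 2-brominated indole C2=C3 bond, with the product kept cold to avoid Meisenheimer rearrangement.

Compound list
1 | 3,4-dibromophenol | Oc1ccc(Br)c(Br)c1 | starting material
2 | 4,5-dibromo-2-iodophenol | Oc1cc(Br)c(Br)cc1I | intermediate
3 | (4,5-dibromo-2-iodophenoxy)trimethylsilane | C[Si](C)(C)Oc1cc(Br)c(Br)cc1I | intermediate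
4 | [4,5-dibromo-2-(trimethylsilyloxy)phenyl]lithium | C[Si](C)(C)Oc1cc(Br)c(Br)cc1[Li] | intermediate
5 | lithium 4,5-dibromo-2-(trimethylsilyl)phenoxide | [Li+].[O-]c1cc(Br)c(Br)cc1[Si](C)(C)C | intermediate
6 | 4,5-dibromo-2-(trimethylsilyl)phenyl trifluoromethanesulfonate | C[Si](C)(C)c1cc(Br)c(Br)cc1OS(=O)(=O)C(F)(F)F | intermediate
7 | aminoacetone hydrochloride | CC(=O)CN.Cl | starting material
8 | 4-toluenesulfonyl chloride | Cc1ccc(cc1)S(Cl)(=O)=O | starting material
9 | 4-methyl-N-(2-oxopropyl)benzenesulfonamide | CC(=O)CNS(=O)(=O)c1ccc(C)cc1 | intermediate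
10 | 4,5-dibromobenzyne | BrC1=CC#CC=C1Br | intermediate
11 | 5,6-dibromo-3-methyl-1-tosylindolin-3-ol (racemic) | CC1(O)CN(S(=O)(=O)c2ccc(C)cc2)c2cc(Br)c(Br)cc21 | intermediate
12 | 5,6-dibromo-3-methyl-1-tosylindole | Cc1cn(S(=O)(=O)c2ccc(C)cc2)c2cc(Br)c(Br)cc12 | intermediate
13 | 2,5,6-tribromo-3-methyl-1-tosylindole | Cc1c(Br)n(S(=O)(=O)c2ccc(C)cc2)c2cc(Br)c(Br)cc12 | intermediate
14 | 2,5,6-tribromo-3-(bromomethyl)-1-tosylindole | BrCc1c(Br)n(S(=O)(=O)c2ccc(C)cc2)c2cc(Br)c(Br)cc12 | intermediate
15 | dimethylamine | CNC | starting material
16 | 2,5,6-tribromo-1-tosylgramine | CN(C)Cc1c(Br)n(S(=O)(=O)c2ccc(C)cc2)c2cc(Br)c(Br)cc12 | intermediate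
17 | 2,5,6-tribromogramine | CN(C)Cc1c(Br)[nH]c2cc(Br)c(Br)cc12 | intermediate
18 | 2,5,6-tribromo-1-methylgramine | CN(C)Cc1c(Br)n(C)c2cc(Br)c(Br)cc12 | intermediate
19 | 2,5,6-tribromo-1-methylgramine N-oxide | Cn1c(Br)c(C[N+](C)(C)[O-])c2cc(Br)c(Br)cc21 | target

Total step count: 10. Longest linear sequence: 9 (steps 1, 2 and 4 to 10).

Steps most likely to fail

Step 4. The aryl anion may be protonated before it reaches the ketone, so that only N-arylation results, or the electron-poor aryne may be used up by oligomerisation or by arylation of the alkoxide. The fallback builds the same ring by an intramolecular Heck closure. It sets out from 4-toluenesulfonyl chloride (8) and purchased 3,4-dibromoaniline F1. Iodination (NIS, AcOH) at the ortho carbon remote from bromine should give 4,5-dibromo-2-iodoaniline F2. Sulfonylation with 8 in pyridine gives N-(4,5-dibromo-2-iodophenyl)-4-methylbenzenesulfonamide F3, and allyl bromide with K2CO3 in DMF gives N-allyl-N-(4,5-dibromo-2-iodophenyl)-4-methylbenzenesulfonamide F4. With Pd(OAc)2, Bu4NCl and NaHCO3 in DMF at 60 °C, zerovalent palladium should insert into the C–I bond in preference to C–Br. A 5-exo-trig carbopalladation and β-hydride elimination then give 5,6-dibromo-3-methylene-1-tosylindoline F5, whose double bond moves into the ring (with a trace of TsOH if needed). The fallback comes back to the route at 12.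

Step 2. Butyllithium may exchange a bromine or attack silicon of the silyl ether, which would scramble the halogen pattern. The fallback replaces lithium by magnesium and the silyl shift by an external silyl electrophile. It sets out from 2, which is silylated to 3 as before. i-PrMgCl·LiCl in THF at −40 °C, an iodine–magnesium exchange that leaves aryl bromides alone, should give [4,5-dibromo-2-(trimethylsilyloxy)phenyl]magnesium chloride F6. Me3SiCl silylates carbon to give [4,5-dibromo-2-(trimethylsilyl)phenoxy]trimethylsilane F7, and K2CO3 in MeOH cleaves only the O–Si bond to give 4,5-dibromo-2-(trimethylsilyl)phenol F8. Tf2O and pyridine in CH2Cl2 at 0 °C then give 6, where the route is rejoined.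

Step 9. Quaternisation of the side-chain amine may compete with methylation at the indole nitrogen. The fallback masks the amine as its borane adduct. It sets out from 17: BH3·THF at 0 °C should complex only the tertiary amine and give 2,5,6-tribromogramine–borane F9. NaH and MeI in DMF then methylate N1 to give 2,5,6-tribromo-1-methylgramine–borane F10. HCl in MeOH at 40 °C followed by NaHCO3 removes the borane and returns the route at 18.

Further compounds
F1 | step 4 | 3,4-dibromoaniline | Nc1ccc(Br)c(Br)c1
F2 | step 4 | 4,5-dibromo-2-iodoaniline | Nc1cc(Br)c(Br)cc1I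
F3 | step 4 | N-(4,5-dibromo-2-iodophenyl)-4-methylbenzenesulfonamide | Cc1ccc(cc1)S(=O)(=O)Nc1cc(Br)c(Br)cc1I
F4 | step 4 | N-allyl-N-(4,5-dibromo-2-iodophenyl)-4-methylbenzenesulfonamide | C=CCN(c1cc(Br)c(Br)cc1I)S(=O)(=O)c1ccc(C)cc1
F5 | step 4 | 5,6-dibromo-3-methylene-1-tosylindoline | C=C1CN(S(=O)(=O)c2ccc(C)cc2)c2cc(Br)c(Br)cc21
F6 | step 2 | [4,5-dibromo-2-(trimethylsilyloxy)phenyl]magnesium chloride | C[Si](C)(C)Oc1cc(Br)c(Br)cc1[Mg]Cl
F7 | step 2 | [4,5-dibromo-2-(trimethylsilyl)phenoxy]trimethylsilane | C[Si](C)(C)Oc1cc(Br)c(Br)cc1[Si](C)(C)C
F8 | step 2 | 4,5-dibromo-2-(trimethylsilyl)phenol | Oc1cc(Br)c(Br)cc1[Si](C)(C)C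
F9 | step 9 | 2,5,6-tribromogramine–borane | C[N+](C)([BH3-])Cc1c(Br)[nH]c2cc(Br)c(Br)cc12
F10 | step 9 | 2,5,6-tribromo-1-methylgramine–borane | C[N+](C)([BH3-])Cc1c(Br)n(C)c2cc(Br)c(Br)cc12
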